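**Two questions.** Two questions stand on each of theta, beta and epsilon: which species holds most of the substrate at the end, and how much of it. We answer both by counting turnovers.

in all of them: substrate 0.10 M
- north-west: reagent 0.20 M; free catalyst 0.75 mM; run made earlier
- north-east: reagent 0.20 M; free catalyst 1.1 mM; run made earlier
- theta: reagent 0.200 M; free catalyst 0.85 mM; time 6.0 min
- beta: reagent 0.200 M; free catalyst 0.65 mM; time 6.0 min
- epsilon: reagent 0.200 M; free catalyst 0.50 mM; time 6.0 min

| run | time / min | substrate / % | product / % | catalyst intermediate D / % | catalyst intermediate C / % |
|---|---|---|---|---|---|
| north-west | 0.333 | 97.3 | 2.7 | 0 | 0 |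
| north-west | 0.833 | 95.8 | 3.6 | 1.3 | 0 |
| north-west | 2.00 | 91.2 | 10.0 | 0 | 1.1 |
| north-west | 4.00 | 82.3 | 17.0 | 0 | 0.2 |
| north-east | 1.00 | 91.8 | 6.9 | 0 | 0.8 |
| north-east | 2.00 | 85.6 | 14.4 | 0.9 | 0.3 |
| north-east | 3.00 | 80.2 | 19.7 | 0.1 | 0.2 |
| north-east | 4.00 | 74.6 | 25.4 | 0 | 0 |

(standard deviation of a reading: 0.5 percentage points)

- steps that have been proposed: reagent + free catalyst -> catalyst intermediate A; free catalyst <-> dormant form; catalyst intermediate D -> free catalyst + product; catalyst intermediate C -> catalyst intermediate D; substrate + catalyst intermediate B -> catalyst intermediate C; catalyst intermediate A <-> by-product + catalyst intermediate B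

- which of these there is most of at the end, counted by the substrate in it, theta (substrate / catalyst intermediate D / catalyst intermediate C / product)
- which of these there is most of at the end, counted by the substrate in it, beta (substrate / catalyst intermediate D / catalyst intermediate C / product)
- which of these there is most of at the end, counted by the substrate in it, epsilon (substrate / catalyst intermediate D / catalyst intermediate C / product)
- amount of the one of these that there is most of at the end, in percent of the substrate charged, theta
- amount of the one of these that there is most of at the end, in percent of the substrate charged, beta
- amount of the one of these that there is most of at the end, in percent of the substrate charged, epsilon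

**Turnover count.** At 4.00 min the north-west substrate stands at 82.3%, which is 5.90 /min of substrate consumed per charged catalyst. The north-east run, at 74.6%, gives 5.77 /min. The two agree although the catalyst charges differ, so we carry their mean, N = 5.84 /min, the turnover frequency: substrate consumed per charged catalyst per minute.

**The curve.** For a catalyst charge c, we draw substrate as a straight line of slope Nc, which in theta, richer in catalyst than beta and epsilon, is 4.96 mM/min. The readings stop at 4.00 min, so the stretch to 6.0 min is extrapolated, and it leaves 70.2% in theta, 77.2% in beta and 82.5% in epsilon. Product crosses substrate at t_x, when half the charge has turned over; in theta that is 10.1 min, and beta and epsilon come later, at 13.2 min and 17.1 min. The end comes before each crossing, so substrate leads in each flask. Intermediates C and D sit on the catalyst, whose charge in theta is 0.850% of the substrate charged, so they do not contend. The line's floor is zero substrate, the limiting reagent, since reagent is charged at twice its amount; the theta line meets that floor at 20.2 min.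

**The forecast.** The forecast names substrate for theta, substrate for beta and substrate for epsilon, at 70.4% (68.5% to 72.5%), 77.4% (75.5% to 79.5%) and 82.6% (80.5% to 85%), from the remark that “Both runs lose substrate almost linearly with time”. In theta it stands 0.20 percentage points above our figure.

**The result.** The flasks end with substrate most in theta at 71.5%, substrate in beta at 77.4% and substrate in epsilon at 82.1%.

    reagent + free catalyst → catalyst intermediate A (k = 2.70 /M/s)
    free catalyst ⇌ dormant form (K = 0.770, k = 0.0340 /s)
    catalyst intermediate D → free catalyst + product (k = 0.960 /s)
    catalyst intermediate C → catalyst intermediate D (k = 0.640 /s)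
    substrate + catalyst intermediate B → catalyst intermediate C (k = 5.00 /M/s)
    catalyst intermediate A ⇌ by-product + catalyst intermediate B (K = 0.0380 M, k = 0.760 /s)

**Counted again.** Theta ran at 5.60 /min against the carried 5.84 /min. The main reason for the gap between theta and epsilon is the difference in concentration of free catalyst: theta keeps 71.5% of its substrate, and with epsilon's charge of free catalyst it keeps 82.1%. For beta's neighbour with 2.60 mM of free catalyst, t_x is 3.29 min, before 6.0 min, and that flask ends with product most, at 64.6%, with 35.1% of substrate left against the 8.95% of the line.

(The data are calculated with made-up constants; the scatter is artificial.)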